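**Plan**

- Retrosynthesis: epoxide → C1=C10 alkene; C11=C13 and lactone bond C12–O6 → C7–CH2CO2t-Bu arm plus C6–OH; C6–H and the C8 isobutyrate → β-hydroxy ketone (Evans–Tishchenko); C7–C11 → enolate alkylation; C8–O → C8–Si. The ten-membered ring is then unmade by cutting C8–C9 while joining C1–C6 (retro-oxy-Cope), and the resulting cyclohexenol is cut at C6–C7, C4–C15 and C1–C10 back to p-benzoquinone monoketal.
- Enabling feature: in ring C1–C10, the epoxide carbons C1/C10 (a masked E-alkene) and the lactone carbinol C6 (a masked ketone) form the cyclodec-5-enone unit C10=C1···C6(=O)–C7–C8–C9. Its transannular C1–C6 bond defines a six-membered ring C1–C6 that already holds the cis C4=C5 bond carrying C15 and O3.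
- Forward order: six-membered ring from the quinone monoketal → ten-membered carbocycle by 6→10 ring expansion (step 9) → γ-lactone (steps 11–14) → epoxide (step 15) → deprotection.
- Stereochemistry: C1 from Rh/BINAP conjugate addition and C3 from CBS reduction. The oxy-Cope chair transfers C1 to C8 and fixes 1(10)E and 4Z. The C8 oxygen then sets C7 (chelated dianion alkylation) and C6 (Evans–Tishchenko). The epoxide comes from attack on the outer face of the ring alkene.

Key step: step 9

Locants C1–C15 are the germacrane locants of the target (C6 lactone CH–O, C7 ring-fusion CH, C8 CH–O-ester, C1/C10 epoxide, C3 CHOH, C14 CH3, C15 CH2OH). PMB = 4-methoxybenzyl.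
Assumption: the sense of induction of the BINAP (step 1) and CBS (step 3) catalysts is taken from their standard models; should it be opposite on these substrates, the other ligand antipode would be used.

**Route**

Step 1
Reactants: 1 4,4-dimethoxycyclohexa-2,5-dien-1-one; 2 isopropenylboronic acid pinacol ester
Product: 3 (5R)-4,4-dimethoxy-5-(prop-1-en-2-yl)cyclohex-2-en-1-one
Conditions: [Rh(cod)OH]2 (2.5 mol%), (R)-BINAP (6 mol%), dioxane/H2O (10:1), 40 °C
Reagents that add atoms: none
Why: Rh(I)/BINAP-catalysed asymmetric 1,4-addition of an alkenylboron reagent (Hayashi–Miyaura) to one of the two homotopic enone arms of the prochiral quinone monoketal, so that the chiral Rh–alkenyl complex alone should set C1 (R).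

Step 2
Reactants: 3 (5R)-4,4-dimethoxy-5-(prop-1-en-2-yl)cyclohex-2-en-1-one
Product: 4 (5R)-2-iodo-4,4-dimethoxy-5-(prop-1-en-2-yl)cyclohex-2-en-1-one
Conditions: I2 (1.5 equiv), pyridine/CH2Cl2 (1:1), 0 to 23 °C
Reagents that add atoms: iodine II
Why: α-iodination of an enone by the pyridine addition/iodination/elimination sequence (Baylis–Hillman-type), which touches neither the ketal nor the isopropenyl group and forms no stereocentre.

Step 3
Reactants: 4 (5R)-2-iodo-4,4-dimethoxy-5-(prop-1-en-2-yl)cyclohex-2-en-1-one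
Product: 5 (1S,5R)-2-iodo-4,4-dimethoxy-5-(prop-1-en-2-yl)cyclohex-2-en-1-ol
Conditions: (R)-Me-CBS (0.2 equiv), catecholborane (1.5 equiv), toluene, −78 °C
Reagents that add atoms: none
Why: Corey–Bakshi–Shibata reduction of a 2-iodoenone, the best substrate class for this catalyst, in which the iodoalkenyl arm acts as the large group so that the catalyst should deliver hydride to give the 3S carbinol (OH trans to isopropenyl) against a modest substrate bias for the cis isomer, while catecholborane spares the 1,1-disubstituted alkene.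

Step 4
Reactants: 5 (1S,5R)-2-iodo-4,4-dimethoxy-5-(prop-1-en-2-yl)cyclohex-2-en-1-ol
Product: 6 (1S,5R)-2-(hydroxymethyl)-4,4-dimethoxy-5-(prop-1-en-2-yl)cyclohex-2-en-1-ol
Conditions: Bu3SnCH2OH (1.5 equiv), Pd(PPh3)4 (5 mol%), dioxane, 90 °C
Reagents that add atoms: (tributylstannyl)methanol OC[Sn](CCCC)(CCCC)CCCC
Why: Stille coupling of an alkenyl iodide in which the α-oxygen makes hydroxymethyl the group that transfers from tin, placing C15 on C4 with the ring alkene fixed at C4=C5.

Step 5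
Reactants: 6 (1S,5R)-2-(hydroxymethyl)-4,4-dimethoxy-5-(prop-1-en-2-yl)cyclohex-2-en-1-ol
Product: 7 (1S,5R)-1-(4-methoxybenzyloxy)-2-[(4-methoxybenzyloxy)methyl]-4,4-dimethoxy-5-(prop-1-en-2-yl)cyclohex-2-ene
Conditions: NaH (2.5 equiv), PMBCl (2.4 equiv), n-Bu4NI (cat.), DMF, 0 to 23 °C
Reagents that add atoms: 4-methoxybenzyl chloride COc1ccc(CCl)cc1
Why: double Williamson etherification, which protects O3 and O15 as ethers stable to organolithiums, potassium bases, fluoride and peracid and removable at the end under neutral oxidative conditions.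

Step 6
Reactants: 7 (1S,5R)-1-(4-methoxybenzyloxy)-2-[(4-methoxybenzyloxy)methyl]-4,4-dimethoxy-5-(prop-1-en-2-yl)cyclohex-2-ene
Product: 8 (4S,6R)-4-(4-methoxybenzyloxy)-3-[(4-methoxybenzyloxy)methyl]-6-(prop-1-en-2-yl)cyclohex-2-en-1-one
Conditions: oxalic acid (0.1 equiv), wet SiO2, CH2Cl2, 23 °C
Reagents that add atoms: water O
Why: mild acid hydrolysis of an allylic dimethyl ketal to the enone (C6 carbonyl), chosen to be gentle enough that C1 next to the new ketone is not epimerised and the isopropenyl group is not drawn into conjugation.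

Step 7
Reactants: 9 (E)-1,2-bis(tributylstannyl)ethene
Product: 11 (E)-benzyldimethyl[2-(tributylstannyl)vinyl]silane, via stannylvinyllithium 10 (not isolated)
Conditions: n-BuLi (1.0 equiv), THF, −78 °C; BnMe2SiCl, −78 to 0 °C
Reagents that add atoms: benzylchlorodimethylsilane C[Si](C)(Cl)Cc1ccccc1
Why: tin–lithium exchange at one terminus of the bis-stannane with retention of the E geometry, followed by silylation of the vinyllithium.

Step 8
Reactants: 11 (E)-benzyldimethyl[2-(tributylstannyl)vinyl]silane; 8 (4S,6R)-4-(4-methoxybenzyloxy)-3-[(4-methoxybenzyloxy)methyl]-6-(prop-1-en-2-yl)cyclohex-2-en-1-one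
Product: 13 (1R,4S,6R)-1-[(E)-2-(benzyldimethylsilyl)vinyl]-4-(4-methoxybenzyloxy)-3-[(4-methoxybenzyloxy)methyl]-6-(prop-1-en-2-yl)cyclohex-2-en-1-ol, via silylvinyllithium 12 (not isolated)
Conditions: 11 (1.6 equiv), n-BuLi (1.5 equiv), THF, −78 °C; then 8, −78 °C; aq NH4Cl
Reagents that add atoms: none
Why: tin–lithium exchange with retention and 1,2-addition of the alkenyllithium to the enone (β-carbon fully substituted), the nucleophile entering anti to the adjacent isopropenyl group so that the two alkenyl groups end up trans (substrate control of the C6 carbinol).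

Step 9
Reactants: 13 (1R,4S,6R)-1-[(E)-2-(benzyldimethylsilyl)vinyl]-4-(4-methoxybenzyloxy)-3-[(4-methoxybenzyloxy)methyl]-6-(prop-1-en-2-yl)cyclohex-2-en-1-ol
Product: 16 (2Z,4S,6E,9R)-9-(benzyldimethylsilyl)-4-(4-methoxybenzyloxy)-3-[(4-methoxybenzyloxy)methyl]-7-methylcyclodeca-2,6-dien-1-one, via potassium alkoxide 14 (not isolated), via potassium enolate 15 (not isolated)
Conditions: KHMDS (1.3 equiv), 18-crown-6 (1.3 equiv), THF, −78 to 23 °C; AcOH, −78 °C
Reagents that add atoms: none
Why: The potassium alkoxide 14 undergoes a [3,3]-sigmatropic shift (anionic oxy-Cope rearrangement) in which the C1–C6 bond of the cyclohexene breaks and C8–C9 forms, so the ten-membered ring arises by 6→10 ring expansion and not by end-to-end closure, and the enolate 15 is protonated at C7 on quench. The closest known reaction is the oxy-Cope ring expansion of trans-1,2-dialkenylcyclohexenols to cyclodecadienones used for germacrane-type rings. Because the two alkenyl groups are trans, the only chair transition state has both ring bonds (C1–C2 and C6–C5) equatorial, which should make the new C1=C10 bond E, while C4=C5 keeps the Z geometry it had in the six-membered ring. The E-vinylsilane places silicon equatorial in that chair, so C9 bonds to one face of C8 only and the configuration of C1, lost as it becomes sp2, is transferred to C8 (R). The step needs the shift to run through the two exocyclic alkenes and not through the ring alkene C4=C5 (a strained boat), which the trans-diequatorial arrangement secures, and it needs the C8 substituent to stay on the enolate, which silicon secures where an alkoxy group would be lost by β-elimination.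

Step 10
Reactants: 16 (2Z,4S,6E,9R)-9-(benzyldimethylsilyl)-4-(4-methoxybenzyloxy)-3-[(4-methoxybenzyloxy)methyl]-7-methylcyclodeca-2,6-dien-1-one
Product: 18 (2Z,4S,6E,9R)-9-hydroxy-4-(4-methoxybenzyloxy)-3-[(4-methoxybenzyloxy)methyl]-7-methylcyclodeca-2,6-dien-1-one, via fluorosilane 17 (not isolated)
Conditions: TBAF (2.2 equiv), THF, 0 °C; then KHCO3, 30% H2O2, MeOH, 23 °C
Reagents that add atoms: hydrogen peroxide OO
Why: Tamao–Fleming oxidation in which fluoride removes the benzyl group from silicon and buffered peroxide converts C8–Si into C8–OH with retention, unmasking the aldol-type β-hydroxy ketone under conditions that spare the alkenes and the PMB ethers.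

Step 11
Reactants: 18 (2Z,4S,6E,9R)-9-hydroxy-4-(4-methoxybenzyloxy)-3-[(4-methoxybenzyloxy)methyl]-7-methylcyclodeca-2,6-dien-1-one
Product: 20 tert-butyl 2-[(1R,3Z,5S,7E,10R)-10-hydroxy-5-(4-methoxybenzyloxy)-4-[(4-methoxybenzyloxy)methyl]-8-methyl-2-oxocyclodeca-3,7-dien-1-yl]acetate, via dilithium oxido-enolate 19 (not isolated)
Conditions: LDA (2.3 equiv), THF, −78 °C; BrCH2CO2t-Bu (1.2 equiv), DMPU, −78 to −50 °C; AcOH, −78 °C
Reagents that add atoms: tert-butyl bromoacetate CC(C)(C)OC(=O)CBr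
Why: Fráter–Seebach-type alkylation of a β-hydroxy ketone dianion, in which the lithium chelate holds O8 in the enolate plane, ring carbon C9 covers one face and the electrophile should enter from the periphery to place the acetate arm on C7 anti to O8; the oxido-enolate cannot β-eliminate and the tert-butyl ester resists the neighbouring alkoxide.

Step 12
Reactants: 20 tert-butyl 2-[(1R,3Z,5S,7E,10R)-10-hydroxy-5-(4-methoxybenzyloxy)-4-[(4-methoxybenzyloxy)methyl]-8-methyl-2-oxocyclodeca-3,7-dien-1-yl]acetate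
Product: 21 tert-butyl 2-[(1S,2R,3Z,5S,7E,10R)-2-hydroxy-5-(4-methoxybenzyloxy)-4-[(4-methoxybenzyloxy)methyl]-8-methyl-10-(2-methylpropanoyloxy)cyclodeca-3,7-dien-1-yl]acetate
Conditions: i-PrCHO (8 equiv), SmI2 (0.3 equiv), THF, −10 °C
Reagents that add atoms: isobutyraldehyde CC(C)C=O
Why: Evans–Tishchenko reduction, in which the samarium-bound hemiacetal formed from the C8 hydroxyl and isobutyraldehyde delivers its hydride intramolecularly to the C6 carbonyl to give the 1,3-anti diol monoester, so that one step should set C6, write the isobutyrate onto O8 and leave O6 as the only free hydroxyl.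

Step 13
Reactants: 21 tert-butyl 2-[(1S,2R,3Z,5S,7E,10R)-2-hydroxy-5-(4-methoxybenzyloxy)-4-[(4-methoxybenzyloxy)methyl]-8-methyl-10-(2-methylpropanoyloxy)cyclodeca-3,7-dien-1-yl]acetate
Product: 22 (3S,6R,7R,8R)-8-isobutyryloxy-3,15-bis(4-methoxybenzyloxy)-13-norgermacra-1(10)E,4Z-dien-12,6-olide (trans-fused γ-lactone; C11 is CH2)
Conditions: CSA (0.2 equiv), CH2Cl2, 23 °C
Reagents that add atoms: none
Why: acid-catalysed lactonisation (intramolecular transesterification of the tert-butyl ester) onto the only free hydroxyl, which closes the trans-fused 12,6-lactone without touching C6 or C7, the alkene C4=C5 being too electron-poor for transannular reaction with C1=C10 under catalytic acid.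

Step 14
Reactants: 22 (3S,6R,7R,8R)-8-isobutyryloxy-3,15-bis(4-methoxybenzyloxy)-13-norgermacra-1(10)E,4Z-dien-12,6-olide
Product: 26 (3S,6R,7R,8R)-8-isobutyryloxy-3,15-bis(4-methoxybenzyloxy)germacra-1(10)E,4Z,11(13)-trien-12,6-olide, via lithium enolate 23 (not isolated), via Mannich base 24 (not isolated), via ammonium iodide 25 (not isolated)
Conditions: LDA (1.1 equiv), THF, −78 °C; Me2N=CH2+ I−, −78 to 0 °C; MeI, MeOH, 23 °C; aq NaHCO3, CH2Cl2
Reagents that add atoms: N,N-dimethylmethyleneiminium iodide (Eschenmoser's salt) C=[N+](C)C.[I-]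
Why: α-methylenation of a γ-lactone by Mannich reaction of its lithium enolate with Eschenmoser's salt, quaternisation and Hofmann-type elimination, the lactone α-CH2 being deprotonated in preference to the hindered isobutyrate methine and no leaving group sitting β to the enolate.

Step 15
Reactants: 26 (3S,6R,7R,8R)-8-isobutyryloxy-3,15-bis(4-methoxybenzyloxy)germacra-1(10)E,4Z,11(13)-trien-12,6-olide
Product: 27 (1R,3S,6R,7R,8R,10R)-1,10-epoxy-8-isobutyryloxy-3,15-bis(4-methoxybenzyloxy)germacra-4Z,11(13)-dien-12,6-olide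
Conditions: m-CPBA (1.1 equiv), NaHCO3, CH2Cl2, 0 °C
Reagents that add atoms: m-chloroperoxybenzoic acid OOC(=O)c1cccc(Cl)c1
Why: Prilezhaev epoxidation of the only electron-rich alkene (C4=C5 carries three allylic oxygens and C11=C13 is conjugated), the peracid attacking the exposed outer face of the E-alkene of the ten-membered ring as in the natural 1β,10α-epoxy series, which should give the 1R,10R epoxide.

Step 16
Reactants: 27 (1R,3S,6R,7R,8R,10R)-1,10-epoxy-8-isobutyryloxy-3,15-bis(4-methoxybenzyloxy)germacra-4Z,11(13)-dien-12,6-olide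
Product: 28 CNP0219050.1, (1R,3S,6R,7R,8R,10R)-1,10-epoxy-3,15-dihydroxy-8-isobutyryloxygermacra-4Z,11(13)-dien-12,6-olide
Conditions: DDQ (2.6 equiv), CH2Cl2/pH 7 buffer (10:1), 0 to 23 °C
Reagents that add atoms: none
Why: oxidative cleavage of both PMB ethers by DDQ (benzylic hydride abstraction, then hydrolysis of the oxocarbenium ion) under buffered neutral conditions that keep the epoxide, the α-methylene lactone and the ester intact.

**Compound list**

1 | 4,4-dimethoxycyclohexa-2,5-dien-1-one | COC1(OC)C=CC(=O)C=C1 | starting material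
2 | isopropenylboronic acid pinacol ester | CC(=C)B1OC(C)(C)C(C)(C)O1 | starting material
3 | (5R)-4,4-dimethoxy-5-(prop-1-en-2-yl)cyclohex-2-en-1-one | COC1(OC)C=CC(=O)C[C@@H]1C(C)=C | intermediate
4 | (5R)-2-iodo-4,4-dimethoxy-5-(prop-1-en-2-yl)cyclohex-2-en-1-one | COC1(OC)C=C(I)C(=O)C[C@@H]1C(C)=C | intermediate
5 | (1S,5R)-2-iodo-4,4-dimethoxy-5-(prop-1-en-2-yl)cyclohex-2-en-1-ol (OH trans to isopropenyl) | COC1(OC)C=C(I)[C@@H](O)C[C@@H]1C(C)=C | intermediate
6 | (1S,5R)-2-(hydroxymethyl)-4,4-dimethoxy-5-(prop-1-en-2-yl)cyclohex-2-en-1-ol | COC1(OC)C=C(CO)[C@@H](O)C[C@@H]1C(C)=C | intermediate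
7 | bis-PMB ether of 6 | COC1(OC)C=C(COCc2ccc(OC)cc2)[C@@H](OCc2ccc(OC)cc2)C[C@@H]1C(C)=C | intermediate
8 | (4S,6R)-4-(4-methoxybenzyloxy)-3-[(4-methoxybenzyloxy)methyl]-6-(prop-1-en-2-yl)cyclohex-2-en-1-one | O=C1C=C(COCc2ccc(OC)cc2)[C@@H](OCc2ccc(OC)cc2)C[C@@H]1C(C)=C | intermediate
9 | (E)-1,2-bis(tributylstannyl)ethene | CCCC[Sn](CCCC)(CCCC)/C=C/[Sn](CCCC)(CCCC)CCCC | starting material
10 | (E)-2-(tributylstannyl)vinyllithium | [Li]/C=C/[Sn](CCCC)(CCCC)CCCC | intermediate
11 | (E)-benzyldimethyl[2-(tributylstannyl)vinyl]silane | CCCC[Sn](CCCC)(CCCC)/C=C/[Si](C)(C)Cc1ccccc1 | intermediate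
12 | (E)-2-(benzyldimethylsilyl)vinyllithium | [Li]/C=C/[Si](C)(C)Cc1ccccc1 | intermediate
13 | (1R,4S,6R)-1-[(E)-2-(benzyldimethylsilyl)vinyl]-4-(4-methoxybenzyloxy)-3-[(4-methoxybenzyloxy)methyl]-6-(prop-1-en-2-yl)cyclohex-2-en-1-ol (alkenyl trans to isopropenyl) | O[C@]1(/C=C/[Si](C)(C)Cc2ccccc2)C=C(COCc2ccc(OC)cc2)[C@@H](OCc2ccc(OC)cc2)C[C@@H]1C(C)=C | intermediate
14 | potassium alkoxide of 13 | [K+].[O-][C@]1(/C=C/[Si](C)(C)Cc2ccccc2)C=C(COCc2ccc(OC)cc2)[C@@H](OCc2ccc(OC)cc2)C[C@@H]1C(C)=C | intermediate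
15 | potassium C6(O)=C7 enolate of 16 (C5 and C8 trans) | [K+].[O-]C=1/C=C(/COCc2ccc(OC)cc2)[C@@H](OCc2ccc(OC)cc2)C/C=C(C)/C[C@@H]([Si](C)(C)Cc2ccccc2)/C=1 | intermediate
16 | (2Z,4S,6E,9R)-9-(benzyldimethylsilyl)-4-(4-methoxybenzyloxy)-3-[(4-methoxybenzyloxy)methyl]-7-methylcyclodeca-2,6-dien-1-one (germacrane locants: 6-oxo, 8R-silyl, 3S) | O=C1/C=C(/COCc2ccc(OC)cc2)[C@@H](OCc2ccc(OC)cc2)C/C=C(C)/C[C@@H]([Si](C)(C)Cc2ccccc2)C1 | intermediate
17 | 9-[fluoro(dimethyl)silyl] analogue of 16 | O=C1/C=C(/COCc2ccc(OC)cc2)[C@@H](OCc2ccc(OC)cc2)C/C=C(C)/C[C@@H]([Si](C)(C)F)C1 | intermediate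
18 | (2Z,4S,6E,9R)-9-hydroxy-4-(4-methoxybenzyloxy)-3-[(4-methoxybenzyloxy)methyl]-7-methylcyclodeca-2,6-dien-1-one | O=C1/C=C(/COCc2ccc(OC)cc2)[C@@H](OCc2ccc(OC)cc2)C/C=C(C)/C[C@@H](O)C1 | intermediate
19 | dilithium C8-oxido C6-enolate of 18 | [Li+].[Li+].[O-]C=1/C=C(/COCc2ccc(OC)cc2)[C@@H](OCc2ccc(OC)cc2)C/C=C(C)/C[C@@H]([O-])/C=1 | intermediate
20 | tert-butyl 2-[(1R,3Z,5S,7E,10R)-10-hydroxy-5-(4-methoxybenzyloxy)-4-[(4-methoxybenzyloxy)methyl]-8-methyl-2-oxocyclodeca-3,7-dien-1-yl]acetate (acetate arm on C7 anti to O8) | O=C1/C=C(/COCc2ccc(OC)cc2)[C@@H](OCc2ccc(OC)cc2)C/C=C(C)/C[C@@H](O)[C@H]1CC(=O)OC(C)(C)C | intermediate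
21 | tert-butyl 2-[(1S,2R,3Z,5S,7E,10R)-2-hydroxy-5-(4-methoxybenzyloxy)-4-[(4-methoxybenzyloxy)methyl]-8-methyl-10-(2-methylpropanoyloxy)cyclodeca-3,7-dien-1-yl]acetate (C6–OH 1,3-anti to C8–O) | O[C@@H]1/C=C(/COCc2ccc(OC)cc2)[C@@H](OCc2ccc(OC)cc2)C/C=C(C)/C[C@@H](OC(=O)C(C)C)[C@H]1CC(=O)OC(C)(C)C | intermediate
22 | (3S,6R,7R,8R)-8-isobutyryloxy-3,15-bis(4-methoxybenzyloxy)-13-norgermacra-1(10)E,4Z-dien-12,6-olide | C1C(=O)O[C@@H]2/C=C(/COCc3ccc(OC)cc3)[C@@H](OCc3ccc(OC)cc3)C/C=C(C)/C[C@@H](OC(=O)C(C)C)[C@@H]12 | intermediate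
23 | lithium enolate of 22 | [Li+].C1=C([O-])O[C@@H]2/C=C(/COCc3ccc(OC)cc3)[C@@H](OCc3ccc(OC)cc3)C/C=C(C)/C[C@@H](OC(=O)C(C)C)[C@@H]12 | intermediate
24 | 11-(dimethylaminomethyl) derivative of 22 (C11 epimers) | CN(C)CC1C(=O)O[C@@H]2/C=C(/COCc3ccc(OC)cc3)[C@@H](OCc3ccc(OC)cc3)C/C=C(C)/C[C@@H](OC(=O)C(C)C)[C@@H]12 | intermediate
25 | trimethylammonium iodide of 24 | [I-].C[N+](C)(C)CC1C(=O)O[C@@H]2/C=C(/COCc3ccc(OC)cc3)[C@@H](OCc3ccc(OC)cc3)C/C=C(C)/C[C@@H](OC(=O)C(C)C)[C@@H]12 | intermediate
26 | (3S,6R,7R,8R)-8-isobutyryloxy-3,15-bis(4-methoxybenzyloxy)germacra-1(10)E,4Z,11(13)-trien-12,6-olide | C=C1C(=O)O[C@@H]2/C=C(/COCc3ccc(OC)cc3)[C@@H](OCc3ccc(OC)cc3)C/C=C(C)/C[C@@H](OC(=O)C(C)C)[C@@H]12 | intermediate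
27 | (1R,3S,6R,7R,8R,10R)-1,10-epoxy-8-isobutyryloxy-3,15-bis(4-methoxybenzyloxy)germacra-4Z,11(13)-dien-12,6-olide | C=C1C(=O)O[C@@H]2/C=C(/COCc3ccc(OC)cc3)[C@@H](OCc3ccc(OC)cc3)C[C@H]4O[C@]4(C)C[C@@H](OC(=O)C(C)C)[C@@H]12 | intermediate
28 | CNP0219050.1, (1R,3S,6R,7R,8R,10R)-1,10-epoxy-3,15-dihydroxy-8-isobutyryloxygermacra-4Z,11(13)-dien-12,6-olide | C=C1C(=O)O[C@@H]2/C=C(/CO)[C@@H](O)C[C@H]3O[C@]3(C)C[C@@H](OC(=O)C(C)C)[C@@H]12 | target

**Count and risks**

Total steps: 16. Longest linear sequence: 15 (steps 1–6 and 8–16; step 7 makes the side fragment 11).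

Step 9 (key step). What may go wrong: the naked potassium alkoxide may attack silicon (benzyl–silicon cleavage or silyl transfer to oxygen) faster than the sigmatropic shift, or part of the material may rearrange through a boat so that the C1-to-C8 transfer is eroded. The fallback separates ring expansion from introduction of the C8 oxygen and sets out from 8. Vinylmagnesium bromide/CeCl3 would give the trans divinyl carbinol F1. KH/18-crown-6 followed by TMSCl would give, by the parent oxy-Cope rearrangement, the ring-expanded trimethylsilyl enol ether F2. Pd(OAc)2 in MeCN (Saegusa–Ito) would give the cross-conjugated trienone F3. Copper-catalysed enantioselective conjugate borylation (B2pin2, CuCl, NaOt-Bu, a Josiphos-type ligand, MeOH) should take the disubstituted C7=C8 enone rather than the β,β-disubstituted C4=C5 one and give the β-boryl ketone F4, with C8 set by the ligand. Oxidation of C–B with NaBO3 proceeds with retention and comes back to the route at 18.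

Step 11. What may go wrong: retro-aldol opening of the ten-membered ring or dehydration of the β-hydroxy ketone during the double deprotonation, or alkylation on the ring-shielded face if the lithium chelate is broken by the cosolvent.

Step 12. What may go wrong: hydride delivery to the wrong face of the C6 carbonyl, if the ring cannot adopt the extended C5–C9 arrangement of the open-chain transition state, which would give the 1,3-syn monoester. The fallback closes the lactone with inversion at C6 instead of retention and sets out from 20. The 6-epi hydroxy ester F5 formed under the step 12 conditions would be converted with MsCl/Et3N at −20 °C into the allylic mesylate F6. On warming, the carbonyl oxygen of the tert-butyl ester should displace the mesylate at C6 (5-exo SN2, loss of isobutene), giving the trans-fused lactone and coming back to the route at 22.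

**Further compounds**

F1 | step 9 | (1R,4S,6R)-1-vinyl-4-(4-methoxybenzyloxy)-3-[(4-methoxybenzyloxy)methyl]-6-(prop-1-en-2-yl)cyclohex-2-en-1-ol | O[C@]1(C=C)C=C(COCc2ccc(OC)cc2)[C@@H](OCc2ccc(OC)cc2)C[C@@H]1C(C)=C
F2 | step 9 | trimethylsilyl enol ether of (2Z,4S,6E)-4-(4-methoxybenzyloxy)-3-[(4-methoxybenzyloxy)methyl]-7-methylcyclodeca-2,6-dien-1-one (C6–OSiMe3, C6=C7) | C[Si](C)(C)OC=1/C=C(/COCc2ccc(OC)cc2)[C@@H](OCc2ccc(OC)cc2)C/C=C(C)/CC/C=1
F3 | step 9 | (2Z,4S,6E,9E)-4-(4-methoxybenzyloxy)-3-[(4-methoxybenzyloxy)methyl]-7-methylcyclodeca-2,6,9-trien-1-one | O=C1/C=C(/COCc2ccc(OC)cc2)[C@@H](OCc2ccc(OC)cc2)C/C=C(C)/C/C=C/1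
F4 | step 9 | (2Z,4S,6E,9R)-4-(4-methoxybenzyloxy)-3-[(4-methoxybenzyloxy)methyl]-7-methyl-9-(4,4,5,5-tetramethyl-1,3,2-dioxaborolan-2-yl)cyclodeca-2,6-dien-1-one | O=C1/C=C(/COCc2ccc(OC)cc2)[C@@H](OCc2ccc(OC)cc2)C/C=C(C)/C[C@@H](B2OC(C)(C)C(C)(C)O2)C1
F5 | step 12 | 6-epimer of 21 (C6–OH 1,3-syn to C8–O) | O[C@H]1/C=C(/COCc2ccc(OC)cc2)[C@@H](OCc2ccc(OC)cc2)C/C=C(C)/C[C@@H](OC(=O)C(C)C)[C@H]1CC(=O)OC(C)(C)C
F6 | step 12 | C6 methanesulfonate of F5 | CS(=O)(=O)O[C@H]1/C=C(/COCc2ccc(OC)cc2)[C@@H](OCc2ccc(OC)cc2)C/C=C(C)/C[C@@H](OC(=O)C(C)C)[C@H]1CC(=O)OC(C)(C)C
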